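## Retrosynthetic overview

- The strategy rests on ring B, the benzene ring of the dihydrobenzofuran (C3a, C4, C5, C6, C7, C7a). It is a 1,4-hydroquinone (C4–OH, C7–OH) whose only other oxygen, the ring ether O1, sits on C7a next to C7–OH, which is the pattern left when an alcohol adds to a 1,4-benzoquinone and the adduct enolises. The last skeletal disconnection is therefore O1–C7a, back to a ring B quinone carrying the (1S,2S)-1,2-diaryl-2-hydroxyethyl chain on C3a, with five MOM ethers removed after the closure.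
- The quinone comes from a para-methoxyphenol (C4–OH, C7–OMe) with PhI(OAc)2 and water, and the phenol from its C4 benzyl ether. The carbinol and diarylmethine centres come from a racemic 1,2,2-triarylethanone by transfer hydrogenation under dynamic kinetic resolution.
- C3–C3a is made by Pd α-arylation of a deoxybenzoin with a ring B bromide that already carries the flavone. The deoxybenzoin comes from 3,5-dihydroxyacetophenone and 4-bromophenol by a first α-arylation.
- The 3-methoxyflavone comes from a 2'-hydroxyacetophenone and 2-(benzyloxy)-3-bromo-5-methoxybenzaldehyde (Claisen–Schmidt, Algar–Flynn–Oyamada, O-methylation). The 6-methyl pattern of ring A is fixed by a symmetric phenol made from 2-methylresorcinol by meta C–H borylation.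
- Ring order: rings A and B are bought as benzene rings, the pyranone ring C closes in step 8, and the dihydrofuran ring D closes last in step 17.

Key step: step 17

Remarks on the chemistry:
- Benzofuran numbering (O1, C2, C3, C3a, C4 to C7, C7a) is used for the atoms of rings B and D in every intermediate.
- The (S,S)-TsDPEN catalyst is assumed to give the (S)-carbinol, as it does with aryl alkyl ketones, with the 3,5-bis(methoxymethoxy)phenyl ring in the aryl site. If the opposite sense is found, the (R,R)-catalyst is used.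

## Route

Step 1
Reactants: 1 2-methylbenzene-1,3-diol
Product: 2 1,3-bis(methoxymethoxy)-2-methylbenzene
Conditions: MOMCl, K2CO3, acetone, rt
Reagents that add atoms: chloromethyl methyl ether, COCCl
Why: Williamson-type O-alkylation of both phenoxides by the α-chloro ether should give the bis-MOM ether, in which C5–H is the only ring C–H without an ortho substituent.

Step 2
Reactants: 2 1,3-bis(methoxymethoxy)-2-methylbenzene
Product: 4 3,5-bis(methoxymethoxy)-4-methylphenol, via arylboronic pinacol ester 3 (not isolated)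
Conditions: [Ir(OMe)(cod)]2 (1.5 mol %), dtbpy (3 mol %), B2pin2 (0.6 equiv), THF, 80 °C; then NaOH, H2O2 (30 %), 0 °C
Reagents that add atoms: hydrogen peroxide, OO
Why: Sterically governed iridium-catalysed C–H borylation (Hartwig–Miyaura type) should take the one C–H flanked by two hydrogens, para to the methyl group, and oxidation of the C–B bond then gives a phenol whose two ortho positions are equivalent.

Step 3
Reactants: 4 3,5-bis(methoxymethoxy)-4-methylphenol
Product: 5 5-(benzyloxy)-1,3-bis(methoxymethoxy)-2-methylbenzene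
Conditions: BnBr, K2CO3, DMF, rt
Reagents that add atoms: benzyl bromide, BrCc1ccccc1
Why: Williamson etherification marks the oxygen that will become O1 of the chromone with a group that can later be removed by hydrogenolysis without touching the MOM ethers.

Step 4
Reactants: 5 5-(benzyloxy)-1,3-bis(methoxymethoxy)-2-methylbenzene
Product: 7 1-[6-(benzyloxy)-2,4-bis(methoxymethoxy)-3-methylphenyl]ethan-1-one, via aryllithium 6 (not isolated)
Conditions: n-BuLi, THF, 0 °C; then MeC(O)N(OMe)Me, −78 °C to 0 °C; H2O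
Reagents that add atoms: N-methoxy-N-methylacetamide, CON(C)C(C)=O
Why: Directed ortho-metalation between the OMOM and OBn groups (the two such positions are equivalent) followed by Weinreb amide acylation, whose chelated adduct stops at the ketone, should place the acetyl group next to the benzylated oxygen.

Step 5
Reactants: 7 1-[6-(benzyloxy)-2,4-bis(methoxymethoxy)-3-methylphenyl]ethan-1-one
Product: 8 1-[6-hydroxy-2,4-bis(methoxymethoxy)-3-methylphenyl]ethan-1-one
Conditions: H2 (1 atm), Pd/C, EtOAc, rt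
Reagents that add atoms: none
Why: Hydrogenolysis of the benzyl ether frees only the hydroxyl that is ortho to the acetyl group and para to the methyl group, which fixes the later chromone as the 6-methyl and not the 8-methyl isomer.

Step 6
Reactants: 9 2-hydroxy-5-methoxybenzaldehyde
Product: 10 3-bromo-2-hydroxy-5-methoxybenzaldehyde
Conditions: Br2, NaOAc, AcOH, rt
Reagents that add atoms: bromine, BrBr
Why: Electrophilic aromatic bromination should go ortho to the free phenol, the only open position that it activates.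

Step 7
Reactants: 10 3-bromo-2-hydroxy-5-methoxybenzaldehyde
Product: 11 2-(benzyloxy)-3-bromo-5-methoxybenzaldehyde
Conditions: BnBr, K2CO3, DMF, 60 °C
Reagents that add atoms: benzyl bromide, BrCc1ccccc1
Why: Williamson etherification protects the future C4 oxygen of ring B as a benzyl ether, so that it can later be freed selectively beside the C7 methyl ether and the MOM ethers.

Step 8
Reactants: 8 1-[6-hydroxy-2,4-bis(methoxymethoxy)-3-methylphenyl]ethan-1-one; 11 2-(benzyloxy)-3-bromo-5-methoxybenzaldehyde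
Product: 13 2-[2-(benzyloxy)-3-bromo-5-methoxyphenyl]-3-hydroxy-5,7-bis(methoxymethoxy)-6-methyl-4H-chromen-4-one, via chalcone 12 (not isolated)
Conditions: KOH, EtOH, rt; then NaOH, H2O2 (30 %), MeOH, 0 °C to rt
Reagents that add atoms: hydrogen peroxide, OO
Why: Claisen–Schmidt condensation gives the 2'-hydroxychalcone, and the Algar–Flynn–Oyamada reaction (phenoxide closure, C3 oxygenation by hydroperoxide, dehydrogenation) should close ring C as the flavonol under basic conditions that keep the MOM and benzyl ethers.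

Step 9
Reactants: 13 2-[2-(benzyloxy)-3-bromo-5-methoxyphenyl]-3-hydroxy-5,7-bis(methoxymethoxy)-6-methyl-4H-chromen-4-one
Product: 14 2-[2-(benzyloxy)-3-bromo-5-methoxyphenyl]-3-methoxy-5,7-bis(methoxymethoxy)-6-methyl-4H-chromen-4-one
Conditions: MeI, K2CO3, acetone, reflux
Reagents that add atoms: iodomethane, CI
Why: Williamson O-methylation of the 3-hydroxyl, the only free hydroxyl, installs the one methyl ether that the target keeps.

Step 10
Reactants: 15 1-(3,5-dihydroxyphenyl)ethan-1-one
Product: 16 1-[3,5-bis(methoxymethoxy)phenyl]ethan-1-one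
Conditions: MOMCl, K2CO3, acetone, rt
Reagents that add atoms: chloromethyl methyl ether, COCCl
Why: Williamson-type O-alkylation of the two phenols, which are far more acidic than the methyl ketone, should give the bis-MOM ether.

Step 11
Reactants: 17 4-bromophenol
Product: 18 1-bromo-4-(methoxymethoxy)benzene
Conditions: MOMCl, K2CO3, acetone, rt
Reagents that add atoms: chloromethyl methyl ether, COCCl
Why: Williamson-type O-alkylation masks the phenol as the same acid-labile ether used elsewhere.

Step 12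
Reactants: 16 1-[3,5-bis(methoxymethoxy)phenyl]ethan-1-one; 18 1-bromo-4-(methoxymethoxy)benzene
Product: 19 1-[3,5-bis(methoxymethoxy)phenyl]-2-[4-(methoxymethoxy)phenyl]ethan-1-one
Conditions: Pd2(dba)3 (1.5 mol %), rac-BINAP (3.6 mol %), NaOtBu, THF, 70 °C
Reagents that add atoms: none
Why: Palladium-catalysed α-arylation of a methyl ketone enolate (Buchwald–Hartwig type) with a chelating bisphosphine should stop at the mono-arylated deoxybenzoin.

Step 13
Reactants: 14 2-[2-(benzyloxy)-3-bromo-5-methoxyphenyl]-3-methoxy-5,7-bis(methoxymethoxy)-6-methyl-4H-chromen-4-one; 19 1-[3,5-bis(methoxymethoxy)phenyl]-2-[4-(methoxymethoxy)phenyl]ethan-1-one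
Product: 20 rac-2-{2-(benzyloxy)-3-[2-[3,5-bis(methoxymethoxy)phenyl]-1-[4-(methoxymethoxy)phenyl]-2-oxoethyl]-5-methoxyphenyl}-3-methoxy-5,7-bis(methoxymethoxy)-6-methyl-4H-chromen-4-one
Conditions: Pd(OAc)2 (5 mol %), XPhos (10 mol %), K3PO4, toluene, 100 °C
Reagents that add atoms: none
Why: Palladium-catalysed α-arylation of the acidic deoxybenzoin with the ortho-alkoxy aryl bromide, using a bulky biarylphosphine and a phosphate base mild enough for the chromone, should form C3–C3a and give the triarylethanone as a racemate.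

Step 14
Reactants: 20 rac-2-{2-(benzyloxy)-3-[2-[3,5-bis(methoxymethoxy)phenyl]-1-[4-(methoxymethoxy)phenyl]-2-oxoethyl]-5-methoxyphenyl}-3-methoxy-5,7-bis(methoxymethoxy)-6-methyl-4H-chromen-4-one
Product: 21 2-{2-(benzyloxy)-3-[(1S,2S)-2-[3,5-bis(methoxymethoxy)phenyl]-2-hydroxy-1-[4-(methoxymethoxy)phenyl]ethyl]-5-methoxyphenyl}-3-methoxy-5,7-bis(methoxymethoxy)-6-methyl-4H-chromen-4-one
Conditions: RuCl[(S,S)-TsDPEN](p-cymene) (3 mol %), HCO2H–DBU (1:1.2), DMF, 40 °C
Reagents that add atoms: none
Why: In this Noyori–Ikariya transfer hydrogenation under dynamic kinetic resolution the doubly benzylic α-hydrogen racemises in the amine-rich medium, the (S,S)-ligand sets the (S)-carbinol, and the ketone enantiomer whose Felkin–Anh preference (the ortho-substituted ring B aryl as the large group anti to hydride) matches that face should react faster, which sets (S) at the diarylmethine carbon.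

Step 15
Reactants: 21 2-{2-(benzyloxy)-3-[(1S,2S)-2-[3,5-bis(methoxymethoxy)phenyl]-2-hydroxy-1-[4-(methoxymethoxy)phenyl]ethyl]-5-methoxyphenyl}-3-methoxy-5,7-bis(methoxymethoxy)-6-methyl-4H-chromen-4-one
Product: 22 2-{3-[(1S,2S)-2-[3,5-bis(methoxymethoxy)phenyl]-2-hydroxy-1-[4-(methoxymethoxy)phenyl]ethyl]-2-hydroxy-5-methoxyphenyl}-3-methoxy-5,7-bis(methoxymethoxy)-6-methyl-4H-chromen-4-one
Conditions: H2 (1 atm), Pd/C, EtOAc–MeOH, rt
Reagents that add atoms: none
Why: Hydrogenolysis of the aryl benzyl ether should be much faster than cleavage of the unactivated benzylic carbinol or reduction of the tetrasubstituted chromone double bond, and it frees the C4 phenol para to the C7 methoxy group.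

Step 16
Reactants: 22 2-{3-[(1S,2S)-2-[3,5-bis(methoxymethoxy)phenyl]-2-hydroxy-1-[4-(methoxymethoxy)phenyl]ethyl]-2-hydroxy-5-methoxyphenyl}-3-methoxy-5,7-bis(methoxymethoxy)-6-methyl-4H-chromen-4-one
Product: 23 2-[(1S,2S)-2-[3,5-bis(methoxymethoxy)phenyl]-2-hydroxy-1-[4-(methoxymethoxy)phenyl]ethyl]-6-[3-methoxy-5,7-bis(methoxymethoxy)-6-methyl-4-oxo-4H-chromen-2-yl]cyclohexa-2,5-diene-1,4-dione
Conditions: PhI(OAc)2 (1.05 equiv), MeCN–H2O (4:1), 0 °C
Reagents that add atoms: water, O
Why: Hypervalent iodine oxidation of a para-methoxyphenol starts by ligand exchange at iodine on the one free phenol, water then adds at C7 and methanol is lost, so the quinone should form without single-electron oxidation of the other electron-rich rings or of the carbinol.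

Step 17
Reactants: 23 2-[(1S,2S)-2-[3,5-bis(methoxymethoxy)phenyl]-2-hydroxy-1-[4-(methoxymethoxy)phenyl]ethyl]-6-[3-methoxy-5,7-bis(methoxymethoxy)-6-methyl-4-oxo-4H-chromen-2-yl]cyclohexa-2,5-diene-1,4-dione
Product: 24 2-[(2S,3S)-2-[3,5-bis(methoxymethoxy)phenyl]-4,7-dihydroxy-3-[4-(methoxymethoxy)phenyl]-2,3-dihydro-1-benzofuran-5-yl]-3-methoxy-5,7-bis(methoxymethoxy)-6-methyl-4H-chromen-4-one
Conditions: Sc(OTf)3 (10 mol %), CH2Cl2–MeCN (4:1), 0.005 M, 0 °C to rt, argon; aq. Na2S2O4 wash
Reagents that add atoms: none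
Why: Sc(OTf)3 binds the quinone carbonyls, the carbinol oxygen adds to C7a (β to C4=O through C3a=C7a, α to C7=O) and tautomerisation gives the aromatic 4,7-diol, so that O1–C7a and ring D form with no change in overall oxidation level. The closest known reaction type is the acid-promoted intramolecular hetero-Michael addition of a side-chain heteroatom to a 1,4-benzoquinone, as in the closure of 2-(2-aminoethyl)- and 2-(2-hydroxyaryl)-1,4-benzoquinones to 5-hydroxyindolines and 2-hydroxydibenzofurans. Ring D closes in the 5-endo-trig mode, which should be tolerated because the acid-bound quinone reacts as a delocalised cation and the product is aromatic. No stereocentre is formed and no bond to C2 or C3 is made or broken, so the (1S,2S) diad of 23 becomes the (2S,3S) trans diad of 24. The step needs site selectivity for C7a over C6 and over reversible hemiketal formation at C4, which the tether secures because the oxygen can reach only C7a productively. It also needs the closure to outrun tautomerisation of the quinone to its quinone methide (which would scramble C3) and hydrogen exchange between product hydroquinone and unreacted quinone; acid instead of base, low temperature and high dilution (first-order closure against second-order exchange) are meant to secure this, and the Na2S2O4 wash returns any oxidised product to 24.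

Step 18
Reactants: 24 2-[(2S,3S)-2-[3,5-bis(methoxymethoxy)phenyl]-4,7-dihydroxy-3-[4-(methoxymethoxy)phenyl]-2,3-dihydro-1-benzofuran-5-yl]-3-methoxy-5,7-bis(methoxymethoxy)-6-methyl-4H-chromen-4-one
Product: 25 2-[(2S,3S)-2-(3,5-dihydroxyphenyl)-4,7-dihydroxy-3-(4-hydroxyphenyl)-2,3-dihydro-1-benzofuran-5-yl]-5,7-dihydroxy-3-methoxy-6-methyl-4H-chromen-4-one
Conditions: HCl (3 M aq.), MeOH, 45 °C, argon; aq. Na2S2O4 wash
Reagents that add atoms: none
Why: Acid-catalysed transacetalisation to methanol should remove all five MOM ethers, while the 3-methyl ether survives and C2, which carries only a meta-dioxygenated aryl group, does not ionise, so the trans diad is kept.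

## Compound list

1 | 2-methylbenzene-1,3-diol | Cc1c(O)cccc1O | starting material
2 | 1,3-bis(methoxymethoxy)-2-methylbenzene | COCOc1cccc(OCOC)c1C | intermediate
3 | 2-[3,5-bis(methoxymethoxy)-4-methylphenyl]-4,4,5,5-tetramethyl-1,3,2-dioxaborolane | COCOc1cc(cc(OCOC)c1C)B1OC(C)(C)C(C)(C)O1 | intermediate
4 | 3,5-bis(methoxymethoxy)-4-methylphenol | COCOc1cc(O)cc(OCOC)c1C | intermediate
5 | 5-(benzyloxy)-1,3-bis(methoxymethoxy)-2-methylbenzene | COCOc1cc(OCc2ccccc2)cc(OCOC)c1C | intermediate
6 | [6-(benzyloxy)-2,4-bis(methoxymethoxy)-3-methylphenyl]lithium | [Li]c1c(OCc2ccccc2)cc(OCOC)c(C)c1OCOC | intermediate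
7 | 1-[6-(benzyloxy)-2,4-bis(methoxymethoxy)-3-methylphenyl]ethan-1-one | CC(=O)c1c(OCc2ccccc2)cc(OCOC)c(C)c1OCOC | intermediate
8 | 1-[6-hydroxy-2,4-bis(methoxymethoxy)-3-methylphenyl]ethan-1-one | CC(=O)c1c(O)cc(OCOC)c(C)c1OCOC | intermediate
9 | 2-hydroxy-5-methoxybenzaldehyde | COc1ccc(O)c(C=O)c1 | starting material
10 | 3-bromo-2-hydroxy-5-methoxybenzaldehyde | COc1cc(Br)c(O)c(C=O)c1 | intermediate
11 | 2-(benzyloxy)-3-bromo-5-methoxybenzaldehyde | COc1cc(Br)c(OCc2ccccc2)c(C=O)c1 | intermediate
12 | (E)-3-[2-(benzyloxy)-3-bromo-5-methoxyphenyl]-1-[6-hydroxy-2,4-bis(methoxymethoxy)-3-methylphenyl]prop-2-en-1-one | COc1cc(Br)c(OCc2ccccc2)c(/C=C/C(=O)c2c(O)cc(OCOC)c(C)c2OCOC)c1 | intermediate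
13 | 2-[2-(benzyloxy)-3-bromo-5-methoxyphenyl]-3-hydroxy-5,7-bis(methoxymethoxy)-6-methyl-4H-chromen-4-one | COc1cc(Br)c(OCc2ccccc2)c(c1)-c1oc2cc(OCOC)c(C)c(OCOC)c2c(=O)c1O | intermediate
14 | 2-[2-(benzyloxy)-3-bromo-5-methoxyphenyl]-3-methoxy-5,7-bis(methoxymethoxy)-6-methyl-4H-chromen-4-one | COc1cc(Br)c(OCc2ccccc2)c(c1)-c1oc2cc(OCOC)c(C)c(OCOC)c2c(=O)c1OC | intermediate
15 | 1-(3,5-dihydroxyphenyl)ethan-1-one | CC(=O)c1cc(O)cc(O)c1 | starting material
16 | 1-[3,5-bis(methoxymethoxy)phenyl]ethan-1-one | CC(=O)c1cc(OCOC)cc(OCOC)c1 | intermediate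
17 | 4-bromophenol | Oc1ccc(Br)cc1 | starting material
18 | 1-bromo-4-(methoxymethoxy)benzene | COCOc1ccc(Br)cc1 | intermediate
19 | 1-[3,5-bis(methoxymethoxy)phenyl]-2-[4-(methoxymethoxy)phenyl]ethan-1-one | COCOc1ccc(CC(=O)c2cc(OCOC)cc(OCOC)c2)cc1 | intermediate
20 | rac-2-{2-(benzyloxy)-3-[2-[3,5-bis(methoxymethoxy)phenyl]-1-[4-(methoxymethoxy)phenyl]-2-oxoethyl]-5-methoxyphenyl}-3-methoxy-5,7-bis(methoxymethoxy)-6-methyl-4H-chromen-4-one | COc1cc(C(C(=O)c2cc(OCOC)cc(OCOC)c2)c2ccc(OCOC)cc2)c(OCc2ccccc2)c(c1)-c1oc2cc(OCOC)c(C)c(OCOC)c2c(=O)c1OC | intermediate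
21 | 2-{2-(benzyloxy)-3-[(1S,2S)-2-[3,5-bis(methoxymethoxy)phenyl]-2-hydroxy-1-[4-(methoxymethoxy)phenyl]ethyl]-5-methoxyphenyl}-3-methoxy-5,7-bis(methoxymethoxy)-6-methyl-4H-chromen-4-one | COc1cc([C@H](c2ccc(OCOC)cc2)[C@H](O)c2cc(OCOC)cc(OCOC)c2)c(OCc2ccccc2)c(c1)-c1oc2cc(OCOC)c(C)c(OCOC)c2c(=O)c1OC | intermediate
22 | 2-{3-[(1S,2S)-2-[3,5-bis(methoxymethoxy)phenyl]-2-hydroxy-1-[4-(methoxymethoxy)phenyl]ethyl]-2-hydroxy-5-methoxyphenyl}-3-methoxy-5,7-bis(methoxymethoxy)-6-methyl-4H-chromen-4-one | COc1cc([C@H](c2ccc(OCOC)cc2)[C@H](O)c2cc(OCOC)cc(OCOC)c2)c(O)c(c1)-c1oc2cc(OCOC)c(C)c(OCOC)c2c(=O)c1OC | intermediate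
23 | 2-[(1S,2S)-2-[3,5-bis(methoxymethoxy)phenyl]-2-hydroxy-1-[4-(methoxymethoxy)phenyl]ethyl]-6-[3-methoxy-5,7-bis(methoxymethoxy)-6-methyl-4-oxo-4H-chromen-2-yl]cyclohexa-2,5-diene-1,4-dione | COc1c(C2=CC(=O)C=C(C2=O)[C@H](c2ccc(OCOC)cc2)[C@H](O)c2cc(OCOC)cc(OCOC)c2)oc2cc(OCOC)c(C)c(OCOC)c2c1=O | intermediate
24 | 2-[(2S,3S)-2-[3,5-bis(methoxymethoxy)phenyl]-4,7-dihydroxy-3-[4-(methoxymethoxy)phenyl]-2,3-dihydro-1-benzofuran-5-yl]-3-methoxy-5,7-bis(methoxymethoxy)-6-methyl-4H-chromen-4-one | COc1c(-c2cc(O)c3c(c2O)[C@H](c2ccc(OCOC)cc2)[C@@H](c2cc(OCOC)cc(OCOC)c2)O3)oc2cc(OCOC)c(C)c(OCOC)c2c1=O | intermediate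
25 | 2-[(2S,3S)-2-(3,5-dihydroxyphenyl)-4,7-dihydroxy-3-(4-hydroxyphenyl)-2,3-dihydro-1-benzofuran-5-yl]-5,7-dihydroxy-3-methoxy-6-methyl-4H-chromen-4-one | COc1c(-c2cc(O)c3c(c2O)[C@H](c2ccc(O)cc2)[C@@H](c2cc(O)cc(O)c2)O3)oc2cc(O)c(C)c(O)c2c1=O | target

## Step count and risks

Total step count: 18. Longest linear sequence: 13 steps (steps 1 to 5, 8, 9, 13 to 18).

Steps most likely to fail:

1. Step 17 (quinone oxa-Michael closure). The 5-endo closure may be slow. Hydrogen exchange between the product hydroquinone and unreacted quinone would then stall the reaction near half conversion and leave an oxidised dihydrobenzofurandione that can aromatise to the benzofuran. Acid-catalysed tautomerisation of the quinone to its quinone methide would also scramble C3. The fallback runs the conjugate addition on the quinone monoketal, which cannot enter redox exchange and is less prone to methide formation. It sets out from 22 and comes back at 24. Oxidation of 22 with PhI(OAc)2 in MeOH at 0 °C should give the 4,4-dimethoxycyclohexadienone (quinone monoketal) F1. Camphorsulfonic acid (cat.) in CH2Cl2 should then bring about addition of the carbinol oxygen to C7a and loss of methanol, giving the 7-methoxy-2,3-dihydrobenzofuran-4-ol F2. F2 is again a para-methoxyphenol, so PhI(OAc)2 in MeCN–H2O at 0 °C should give the 2,3-dihydrobenzofuran-4,7-dione F3, which is reduced at once with aqueous Na2S2O4 to 24.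

2. Step 14 (transfer hydrogenation under dynamic kinetic resolution). The catalyst-preferred carbonyl face and the Felkin–Anh preference may fall on different enantiomers of the ketone, or racemisation of the diarylmethine may be slower than reduction. Either way the (S)-carbinol would form mainly beside an (R)-diarylmethine, which leads to the cis-dihydrobenzofuran series. The fallback sets the diarylmethine first and corrects the carbinol by inversion. It sets out from 20 and comes back at 21. Reduction of 20 with RuCl[(R,R)-TsDPEN](p-cymene) under the same conditions should give the (1S,2R)-alcohol F4, with the diarylmethine correct and the carbinol inverted. Mitsunobu esterification (4-nitrobenzoic acid, PPh3, DIAD, THF, 0 °C) inverts the carbinol to the (1S,2S) 4-nitrobenzoate F5, and K2CO3 in MeOH at rt frees 21.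

3. Step 8 (Algar–Flynn–Oyamada reaction). With an alkoxy group at C6' the chalcone may close through its α-carbon to the five-membered aurone and not to the flavonol. The fallback separates ring closure from C3 oxygenation. It sets out from chalcone 12, isolated after the condensation, and comes back at 13. NaOAc in EtOH at reflux should cyclise 12 to the flavanone F6, DDQ in dioxane at 90 °C dehydrogenates it to the flavone F7, and dimethyldioxirane (acetone–CH2Cl2, 0 °C), followed by opening of the 2,3-epoxide on silica gel, gives 13.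

Further compounds
F1 | step 17 | 2-{5-[(1S,2S)-2-[3,5-bis(methoxymethoxy)phenyl]-2-hydroxy-1-[4-(methoxymethoxy)phenyl]ethyl]-3,3-dimethoxy-6-oxocyclohexa-1,4-dien-1-yl}-3-methoxy-5,7-bis(methoxymethoxy)-6-methyl-4H-chromen-4-one | COc1c(C2=CC(OC)(OC)C=C(C2=O)[C@H](c2ccc(OCOC)cc2)[C@H](O)c2cc(OCOC)cc(OCOC)c2)oc2cc(OCOC)c(C)c(OCOC)c2c1=O
F2 | step 17 | 2-[(2S,3S)-2-[3,5-bis(methoxymethoxy)phenyl]-4-hydroxy-7-methoxy-3-[4-(methoxymethoxy)phenyl]-2,3-dihydro-1-benzofuran-5-yl]-3-methoxy-5,7-bis(methoxymethoxy)-6-methyl-4H-chromen-4-one | COc1c(-c2cc(OC)c3c(c2O)[C@H](c2ccc(OCOC)cc2)[C@@H](c2cc(OCOC)cc(OCOC)c2)O3)oc2cc(OCOC)c(C)c(OCOC)c2c1=O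
F3 | step 17 | 2-[(2S,3S)-2-[3,5-bis(methoxymethoxy)phenyl]-3-[4-(methoxymethoxy)phenyl]-4,7-dioxo-2,3,4,7-tetrahydro-1-benzofuran-5-yl]-3-methoxy-5,7-bis(methoxymethoxy)-6-methyl-4H-chromen-4-one | COc1c(C2=CC(=O)C3=C(C2=O)[C@H](c2ccc(OCOC)cc2)[C@@H](c2cc(OCOC)cc(OCOC)c2)O3)oc2cc(OCOC)c(C)c(OCOC)c2c1=O
F4 | step 14 | 2-{2-(benzyloxy)-3-[(1S,2R)-2-[3,5-bis(methoxymethoxy)phenyl]-2-hydroxy-1-[4-(methoxymethoxy)phenyl]ethyl]-5-methoxyphenyl}-3-methoxy-5,7-bis(methoxymethoxy)-6-methyl-4H-chromen-4-one | COc1cc([C@H](c2ccc(OCOC)cc2)[C@@H](O)c2cc(OCOC)cc(OCOC)c2)c(OCc2ccccc2)c(c1)-c1oc2cc(OCOC)c(C)c(OCOC)c2c(=O)c1OC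
F5 | step 14 | (1S,2S)-2-{2-(benzyloxy)-5-methoxy-3-[3-methoxy-5,7-bis(methoxymethoxy)-6-methyl-4-oxo-4H-chromen-2-yl]phenyl}-1-[3,5-bis(methoxymethoxy)phenyl]-2-[4-(methoxymethoxy)phenyl]ethyl 4-nitrobenzoate | COc1cc([C@H](c2ccc(OCOC)cc2)[C@H](OC(=O)c2ccc(cc2)[N+](=O)[O-])c2cc(OCOC)cc(OCOC)c2)c(OCc2ccccc2)c(c1)-c1oc2cc(OCOC)c(C)c(OCOC)c2c(=O)c1OC
F6 | step 8 | rac-2-[2-(benzyloxy)-3-bromo-5-methoxyphenyl]-5,7-bis(methoxymethoxy)-6-methyl-2,3-dihydro-4H-chromen-4-one | COc1cc(Br)c(OCc2ccccc2)c(c1)C1CC(=O)c2c(OCOC)c(C)c(OCOC)cc2O1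
F7 | step 8 | 2-[2-(benzyloxy)-3-bromo-5-methoxyphenyl]-5,7-bis(methoxymethoxy)-6-methyl-4H-chromen-4-one | COc1cc(Br)c(OCc2ccccc2)c(c1)-c1cc(=O)c2c(OCOC)c(C)c(OCOC)cc2o1
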